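**Retrosynthetic overview** (labdane numbering: ring A = C1–C5 and C10, ring B = C5–C10, C17 = exocyclic CH2, C11–C16 = side chain)
1. Target ⇐ tert-butyl ester / TBS ether 18 by acetylation and ester cleavage; the C13=C14 geometry and the C12–C13 bond come from syn-carbocupration of a 4-silyloxybut-2-ynoate by the C12 organocopper.
2. C8=CH2 ⇐ C8 ketone (the oxygen of the starting anisole); ring A (C1–C10 bond, C5–H, C2–OMe) ⇐ proton-initiated cation–olefin cyclisation with methanol capture onto the tetrasubstituted alkene of a cyclohexenol.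
3. C9 stereocentre ⇐ palladium-catalysed enantioselective decarboxylative protonation; C9–C11 bond and the 1,4-diene of ring B ⇐ Birch reductive alkylation of a benzoic acid (key step).
4. Arene ⇐ 3-bromo-6-methoxy-2-methylbenzoic acid + acetone + allylsilane (C4 with its two methyls, C3, C2, C1).
5. Ring order: ring B comes from the arene; ring A is closed second.

Assumption: the ligand antipode in step 5 is the one that delivers (S)-9; the first run shows the sense of induction with t-BuPHOX.

**Step 1**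
Reactants: 1 3-bromo-6-methoxy-2-methylbenzoic acid
Product: 3 3-(2-hydroxypropan-2-yl)-6-methoxy-2-methylbenzoic acid, via dilithio benzoate 2 (not isolated)
Conditions: n-BuLi (2.2 equiv), THF, −78 °C; acetone, −78 → 0 °C; aq HCl
Reagents that add atoms: acetone, CC(C)=O
Why: Bromine–lithium exchange on the lithium carboxylate followed by organolithium 1,2-addition to acetone places the future C4 with both methyls on the ring carbon para to the methoxy group; no stereocentre is formed.

**Step 2**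
Reactants: 3 3-(2-hydroxypropan-2-yl)-6-methoxy-2-methylbenzoic acid
Product: 4 6-methoxy-2-methyl-3-(2-methylpent-4-en-2-yl)benzoic acid
Conditions: allylSiMe3 (2 equiv), InCl3 (5 mol %), ClCH2CH2Cl, 60 °C
Reagents that add atoms: allyltrimethylsilane, C=CC[Si](C)(C)C
Why: Lewis-acid-catalysed SN1 allylation (Hosomi–Sakurai type) of the tertiary benzylic alcohol, whose cation is stabilised by the para-methoxy group, builds the quaternary C4 and the C3–C2=C1 unit; no stereocentre.

**Step 3 (key step)**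
Reactants: 4 6-methoxy-2-methyl-3-(2-methylpent-4-en-2-yl)benzoic acid
Product: 6 racemic 1-(2-chloroethyl)-2-methoxy-6-methyl-5-(2-methylpent-4-en-2-yl)cyclohexa-2,5-diene-1-carboxylic acid, via dilithium dienediolate 5 (not isolated)
Conditions: Li (2.5 equiv), NH3(l)/THF, t-BuOH (1 equiv), −78 °C; BrCH2CH2Cl, −78 → −33 °C; NH4Cl then cold dilute HCl to pH 3
Reagents that add atoms: 1-bromo-2-chloroethane, ClCCBr
Why: Birch reductive alkylation, in which the carboxylate fixes the 1,4-dihydro pattern so that the methoxy, methyl and tert-alkyl carbons stay sp2 and the dienediolate is alkylated at the carboxyl-bearing carbon to make C9–C11; the new quaternary carbon is racemic and is corrected in step 5.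

**Step 4**
Reactants: 6 racemic 1-(2-chloroethyl)-2-methoxy-6-methyl-5-(2-methylpent-4-en-2-yl)cyclohexa-2,5-diene-1-carboxylic acid
Product: 8 racemic prop-2-en-1-yl 1-(2-chloroethyl)-2-methyl-3-(2-methylpent-4-en-2-yl)-6-oxocyclohex-2-ene-1-carboxylate, via allyl ester enol ether 7 (not isolated)
Conditions: Cs2CO3, allyl bromide, DMF, 0 °C → rt; then 1 M HCl, THF, 0 °C
Reagents that add atoms: allyl bromide, C=CCBr; water, O
Why: Carboxylate O-alkylation followed by acid hydrolysis of the methyl enol ether unmasks a β-keto allyl ester whose α-carbon is quaternary, so the ketone can neither decarboxylate nor pull the alkene into conjugation.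

**Step 5**
Reactants: 8 racemic prop-2-en-1-yl 1-(2-chloroethyl)-2-methyl-3-(2-methylpent-4-en-2-yl)-6-oxocyclohex-2-ene-1-carboxylate
Product: 9 (2S)-2-(2-chloroethyl)-3-methyl-4-(2-methylpent-4-en-2-yl)cyclohex-3-en-1-one
Conditions: Pd(OAc)2 (10 mol %), t-BuPHOX (12.5 mol %, antipode that gives (S)-9), HCO2H (6 equiv), 4 Å MS, 1,4-dioxane, 40 °C
Reagents that add atoms: none
Why: Palladium-catalysed enantioselective decarboxylative protonation (Stoltz type), in which ionisation of the allyl ester and loss of CO2 give a PHOX-bound palladium enolate that formic acid protonates at the α-carbon, setting C9 from either enantiomer of 8.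

**Step 6**
Reactants: 9 (2S)-2-(2-chloroethyl)-3-methyl-4-(2-methylpent-4-en-2-yl)cyclohex-3-en-1-one
Product: 10 (1R,2S)-2-(2-chloroethyl)-3-methyl-4-(2-methylpent-4-en-2-yl)cyclohex-3-en-1-ol
Conditions: LiBH(s-Bu)3, THF, −78 °C; aq NH4Cl
Reagents that add atoms: none
Why: Bulky-hydride (Selectride) reduction from the face opposite the neighbouring C9 chain gives the cis alcohol, which masks the ketone as a non-enolisable, acid-stable group (C8 is re-oxidised in step 8).

**Step 7**
Reactants: 10 (1R,2S)-2-(2-chloroethyl)-3-methyl-4-(2-methylpent-4-en-2-yl)cyclohex-3-en-1-ol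
Product: 11 (1S,2R,4aR,7R,8aR)-1-(2-chloroethyl)-7-methoxy-5,5,8a-trimethyldecahydronaphthalen-2-ol
Conditions: TfOH (0.3 equiv), MeOH (20 equiv), (CF3)2CHOH–CH2Cl2, 0 °C
Reagents that add atoms: methanol, CO
Why: Proton-initiated cation–olefin cyclisation with solvent capture (Stork–Eschenmoser/Johnson type), in which protonation of the strained tetrasubstituted alkene at C5 gives the tertiary C10 cation, the terminal alkene carbon C1 adds anti to the C9 chain through a chair that keeps the C10 methyl axial (trans ring fusion), and methanol traps the C2 cation from the face away from the two axial methyls (equatorial OMe).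

**Step 8**
Reactants: 11 (1S,2R,4aR,7R,8aR)-1-(2-chloroethyl)-7-methoxy-5,5,8a-trimethyldecahydronaphthalen-2-ol
Product: 12 (1S,4aR,7R,8aR)-1-(2-chloroethyl)-7-methoxy-5,5,8a-trimethyloctahydronaphthalen-2(1H)-one
Conditions: Dess–Martin periodinane, pyridine, CH2Cl2, 0 °C → rt
Reagents that add atoms: none
Why: Dess–Martin oxidation of the secondary alcohol under non-basic conditions, so that C9 keeps its configuration and the γ-chloride is not displaced by an enolate.

**Step 9**
Reactants: 12 (1S,4aR,7R,8aR)-1-(2-chloroethyl)-7-methoxy-5,5,8a-trimethyloctahydronaphthalen-2(1H)-one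
Product: 13 (1R,4aR,7R,8aR)-1-(2-chloroethyl)-7-methoxy-5,5,8a-trimethyl-2-methylidenedecahydronaphthalene
Conditions: Zn, CH2Br2, TiCl4, THF–CH2Cl2, 0 °C → rt
Reagents that add atoms: dibromomethane, BrCBr
Why: Takai–Lombardo methylenation, a non-basic Wittig surrogate for hindered enolisable ketones, installs the exocyclic C8=C17 without epimerising C9 or closing a cyclopropane onto the chloride.

**Step 10**
Reactants: 14 tert-butyl(dimethyl)(prop-2-yn-1-yloxy)silane
Product: 16 tert-butyl 4-{[tert-butyl(dimethyl)silyl]oxy}but-2-ynoate, via lithium acetylide 15 (not isolated)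
Conditions: n-BuLi, THF, −78 °C; Boc2O, −78 → 0 °C; aq NH4Cl
Reagents that add atoms: di-tert-butyl dicarbonate, CC(C)(C)OC(=O)OC(=O)OC(C)(C)C
Why: Deprotonation of the terminal alkyne and C-acylation of the lithium acetylide give the ynoate that carries C13–C16.

**Step 11**
Reactants: 13 (1R,4aR,7R,8aR)-1-(2-chloroethyl)-7-methoxy-5,5,8a-trimethyl-2-methylidenedecahydronaphthalene; 16 tert-butyl 4-{[tert-butyl(dimethyl)silyl]oxy}but-2-ynoate
Product: 18 tert-butyl (2Z)-3-({[tert-butyl(dimethyl)silyl]oxy}methyl)-5-[(1R,4aR,7R,8aR)-7-methoxy-5,5,8a-trimethyl-2-methylidenedecahydronaphthalen-1-yl]pent-2-enoate, via alkylmagnesium chloride 17 (not isolated)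
Conditions: Mg (I2-activated), THF, 60 °C; CuBr·SMe2 (1 equiv), −78 °C; 16, −78 → −50 °C; aq NH4Cl
Reagents that add atoms: none
Why: Grignard formation followed by syn-carbocupration of the ynoate (organocopper conjugate addition) and protonation with retention puts C12 and H on the same side of C13=C14, so CH2OTBS and the ester end up cis as in the target.

**Step 12**
Reactants: 18 tert-butyl (2Z)-3-({[tert-butyl(dimethyl)silyl]oxy}methyl)-5-[(1R,4aR,7R,8aR)-7-methoxy-5,5,8a-trimethyl-2-methylidenedecahydronaphthalen-1-yl]pent-2-enoate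
Product: 20 tert-butyl (2Z)-3-(acetoxymethyl)-5-[(1R,4aR,7R,8aR)-7-methoxy-5,5,8a-trimethyl-2-methylidenedecahydronaphthalen-1-yl]pent-2-enoate, via hydroxy ester 19 (not isolated)
Conditions: HF·pyridine, pyridine, THF, 0 °C; then Ac2O, DMAP, 0 °C → rt
Reagents that add atoms: acetic anhydride, CC(=O)OC(C)=O
Why: Fluoride desilylation with immediate acetylation in the same flask, the bulky tert-butyl ester slowing lactonisation of the cis hydroxy ester long enough for the acetate to go on.

**Step 13**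
Reactants: 20 tert-butyl (2Z)-3-(acetoxymethyl)-5-[(1R,4aR,7R,8aR)-7-methoxy-5,5,8a-trimethyl-2-methylidenedecahydronaphthalen-1-yl]pent-2-enoate
Product: 22 (2Z)-3-(acetoxymethyl)-5-[(1R,4aR,7R,8aR)-7-methoxy-5,5,8a-trimethyl-2-methylidenedecahydronaphthalen-1-yl]pent-2-enoic acid, via trimethylsilyl ester 21 (not isolated)
Conditions: TMSOTf, 2,6-lutidine, CH2Cl2, 0 °C; then pH 5 aqueous buffer
Reagents that add atoms: none
Why: Silyl-triflate cleavage of the tert-butyl ester (loss of isobutene to the silyl ester, hydrolysed on work-up) under buffered non-protic conditions that spare the exocyclic alkene, the allylic acetate and the methyl ether, so no free cis hydroxy acid is ever formed.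

**Compound list**
1 | 3-bromo-6-methoxy-2-methylbenzoic acid (bulk agrochemical intermediate) | COc1ccc(Br)c(C)c1C(=O)O | starting material
2 | lithium 3-lithio-6-methoxy-2-methylbenzoate | COc1ccc([Li])c(C)c1C(=O)[O-].[Li+] | intermediate
3 | 3-(2-hydroxypropan-2-yl)-6-methoxy-2-methylbenzoic acid | COc1ccc(C(C)(C)O)c(C)c1C(=O)O | intermediate
4 | 6-methoxy-2-methyl-3-(2-methylpent-4-en-2-yl)benzoic acid | COc1ccc(C(C)(C)CC=C)c(C)c1C(=O)O | intermediate
5 | dilithium [2-methoxy-6-methyl-5-(2-methylpent-4-en-2-yl)cyclohexa-2,5-dien-1-ylidene]methanediolate | COC1=CCC(C(C)(C)CC=C)=C(C)C1=C([O-])[O-].[Li+].[Li+] | intermediate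
6 | racemic 1-(2-chloroethyl)-2-methoxy-6-methyl-5-(2-methylpent-4-en-2-yl)cyclohexa-2,5-diene-1-carboxylic acid | COC1=CCC(C(C)(C)CC=C)=C(C)C1(CCCl)C(=O)O | intermediate
7 | racemic prop-2-en-1-yl 1-(2-chloroethyl)-2-methoxy-6-methyl-5-(2-methylpent-4-en-2-yl)cyclohexa-2,5-diene-1-carboxylate | COC1=CCC(C(C)(C)CC=C)=C(C)C1(CCCl)C(=O)OCC=C | intermediate
8 | racemic prop-2-en-1-yl 1-(2-chloroethyl)-2-methyl-3-(2-methylpent-4-en-2-yl)-6-oxocyclohex-2-ene-1-carboxylate | O=C1CCC(C(C)(C)CC=C)=C(C)C1(CCCl)C(=O)OCC=C | intermediate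
9 | (2S)-2-(2-chloroethyl)-3-methyl-4-(2-methylpent-4-en-2-yl)cyclohex-3-en-1-one | O=C1CCC(C(C)(C)CC=C)=C(C)[C@@H]1CCCl | intermediate
10 | (1R,2S)-2-(2-chloroethyl)-3-methyl-4-(2-methylpent-4-en-2-yl)cyclohex-3-en-1-ol (OH cis to the chloroethyl chain) | O[C@@H]1CCC(C(C)(C)CC=C)=C(C)[C@@H]1CCCl | intermediate
11 | (1S,2R,4aR,7R,8aR)-1-(2-chloroethyl)-7-methoxy-5,5,8a-trimethyldecahydronaphthalen-2-ol (trans-decalin; OMe and chloroethyl equatorial, OH axial) | O[C@@H]1CC[C@@H]2C(C)(C)C[C@@H](OC)C[C@@]2(C)[C@@H]1CCCl | intermediate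
12 | (1S,4aR,7R,8aR)-1-(2-chloroethyl)-7-methoxy-5,5,8a-trimethyloctahydronaphthalen-2(1H)-one | O=C1CC[C@@H]2C(C)(C)C[C@@H](OC)C[C@@]2(C)[C@@H]1CCCl | intermediate
13 | (1R,4aR,7R,8aR)-1-(2-chloroethyl)-7-methoxy-5,5,8a-trimethyl-2-methylidenedecahydronaphthalene | C=C1CC[C@@H]2C(C)(C)C[C@@H](OC)C[C@@]2(C)[C@@H]1CCCl | intermediate
14 | tert-butyl(dimethyl)(prop-2-yn-1-yloxy)silane | C#CCO[Si](C)(C)C(C)(C)C | starting material
15 | lithium 3-{[tert-butyl(dimethyl)silyl]oxy}prop-1-yn-1-ide | [Li]C#CCO[Si](C)(C)C(C)(C)C | intermediate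
16 | tert-butyl 4-{[tert-butyl(dimethyl)silyl]oxy}but-2-ynoate | CC(C)(C)OC(=O)C#CCO[Si](C)(C)C(C)(C)C | intermediate
17 | {2-[(1R,4aR,7R,8aR)-7-methoxy-5,5,8a-trimethyl-2-methylidenedecahydronaphthalen-1-yl]ethyl}magnesium chloride | C=C1CC[C@@H]2C(C)(C)C[C@@H](OC)C[C@@]2(C)[C@@H]1CC[Mg]Cl | intermediate
18 | tert-butyl (2Z)-3-({[tert-butyl(dimethyl)silyl]oxy}methyl)-5-[(1R,4aR,7R,8aR)-7-methoxy-5,5,8a-trimethyl-2-methylidenedecahydronaphthalen-1-yl]pent-2-enoate | C=C1CC[C@@H]2C(C)(C)C[C@@H](OC)C[C@@]2(C)[C@@H]1CC/C(=C/C(=O)OC(C)(C)C)CO[Si](C)(C)C(C)(C)C | intermediate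
19 | tert-butyl (2Z)-3-(hydroxymethyl)-5-[(1R,4aR,7R,8aR)-7-methoxy-5,5,8a-trimethyl-2-methylidenedecahydronaphthalen-1-yl]pent-2-enoate | C=C1CC[C@@H]2C(C)(C)C[C@@H](OC)C[C@@]2(C)[C@@H]1CC/C(=C/C(=O)OC(C)(C)C)CO | intermediate
20 | tert-butyl (2Z)-3-(acetoxymethyl)-5-[(1R,4aR,7R,8aR)-7-methoxy-5,5,8a-trimethyl-2-methylidenedecahydronaphthalen-1-yl]pent-2-enoate | C=C1CC[C@@H]2C(C)(C)C[C@@H](OC)C[C@@]2(C)[C@@H]1CC/C(=C/C(=O)OC(C)(C)C)COC(C)=O | intermediate
21 | trimethylsilyl (2Z)-3-(acetoxymethyl)-5-[(1R,4aR,7R,8aR)-7-methoxy-5,5,8a-trimethyl-2-methylidenedecahydronaphthalen-1-yl]pent-2-enoate | C=C1CC[C@@H]2C(C)(C)C[C@@H](OC)C[C@@]2(C)[C@@H]1CC/C(=C/C(=O)O[Si](C)(C)C)COC(C)=O | intermediate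
22 | (2Z)-3-(acetoxymethyl)-5-[(1R,4aR,7R,8aR)-7-methoxy-5,5,8a-trimethyl-2-methylidenedecahydronaphthalen-1-yl]pent-2-enoic acid (CNP0155807.1; labdane numbering 2R,5R,9R,10R) | C=C1CC[C@@H]2C(C)(C)C[C@@H](OC)C[C@@]2(C)[C@@H]1CC/C(=C/C(=O)O)COC(C)=O | target

**Step count**
Total: 13 steps. Longest linear sequence: 12 steps (steps 1–9 and 11–13); step 10 is a one-step side branch.

**Three steps most likely to fail**

Step 7 (ring A closure). A monosubstituted alkene is a weak terminator, the C10 cation can undergo hydride or methyl shifts, and the trans ring fusion rests on a chair preference rather than on a concerted anti addition, so the cis-fused isomer may compete. The fallback sets out from 10 and comes back at 11. Tsuji–Wacker oxidation (PdCl2, CuCl, O2, DMF–H2O) of the terminal alkene gives the methyl ketone 4-[(3S,4R)-3-(2-chloroethyl)-4-hydroxy-2-methylcyclohex-1-en-1-yl]-4-methylpentan-2-one F7. Acid (MsOH, CH2Cl2) then closes ring A by attack of the ketone enol carbon C1 on the C10 cation (cation–enol cyclisation, a better π-nucleophile and no secondary cation), giving the 2-oxo analogue of 11 F8. SmI2/H2O/Et3N reduces the C2 ketone through the ketyl to the equatorial alcohol, the 2-hydroxy analogue of 11 F9. Ag2O/MeI methylates the unhindered equatorial C2 hydroxyl (the C8 hydroxyl is axial and flanked by C9 and the angular methyl), giving 11.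

Step 3 (Birch reductive alkylation). The enediolate carbon is flanked by two ortho substituents, and 1-bromo-2-chloroethane can eliminate or transfer bromine instead of alkylating. The fallback sets out from 4 and comes back at 8, separating dearomatisation from C–C bond formation. Birch reduction with a proton quench (Li, NH3, t-BuOH; NH4Cl) gives 2-methoxy-6-methyl-5-(2-methylpent-4-en-2-yl)cyclohexa-2,5-diene-1-carboxylic acid F1. Cs2CO3/allyl bromide gives its prop-2-en-1-yl ester F2, and 1 M HCl unmasks prop-2-en-1-yl 2-methyl-3-(2-methylpent-4-en-2-yl)-6-oxocyclohex-2-ene-1-carboxylate F3. C-Alkylation of this β-keto ester at its doubly activated carbon (K2CO3, 1-bromo-2-chloroethane, DMF) gives 8.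

Step 5 (enantioselective protonation). The enolate is a hindered dienolate, so the ee may be moderate and γ-protonation to the conjugated enone is possible. The fallback sets out from 8 and comes back at 10, replacing asymmetric catalysis by an enzymatic resolution. Non-selective decarboxylation (Pd(PPh3)4, HCO2H–Et3N) gives racemic 2-(2-chloroethyl)-3-methyl-4-(2-methylpent-4-en-2-yl)cyclohex-3-en-1-one F4. LiBH(s-Bu)3 gives the racemic cis alcohol F5. Lipase-catalysed acylation (Burkholderia cepacia lipase, vinyl acetate) esterifies the (1R)-carbinol (Kazlauskas rule) to (1R,2S)-2-(2-chloroethyl)-3-methyl-4-(2-methylpent-4-en-2-yl)cyclohex-3-en-1-yl acetate F6, which is separated from the unreacted enantiomer. K2CO3/MeOH then releases 10.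

**Further compounds**
F1 | step 3 | 2-methoxy-6-methyl-5-(2-methylpent-4-en-2-yl)cyclohexa-2,5-diene-1-carboxylic acid | COC1=CCC(C(C)(C)CC=C)=C(C)C1C(=O)O
F2 | step 3 | prop-2-en-1-yl 2-methoxy-6-methyl-5-(2-methylpent-4-en-2-yl)cyclohexa-2,5-diene-1-carboxylate | COC1=CCC(C(C)(C)CC=C)=C(C)C1C(=O)OCC=C
F3 | step 3 | prop-2-en-1-yl 2-methyl-3-(2-methylpent-4-en-2-yl)-6-oxocyclohex-2-ene-1-carboxylate (racemic) | O=C1CCC(C(C)(C)CC=C)=C(C)C1C(=O)OCC=C
F4 | step 5 | racemic 2-(2-chloroethyl)-3-methyl-4-(2-methylpent-4-en-2-yl)cyclohex-3-en-1-one | O=C1CCC(C(C)(C)CC=C)=C(C)C1CCCl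
F5 | step 5 | racemic cis-2-(2-chloroethyl)-3-methyl-4-(2-methylpent-4-en-2-yl)cyclohex-3-en-1-ol (1:1 mixture of enantiomers) | O[C@@H]1CCC(C(C)(C)CC=C)=C(C)[C@@H]1CCCl.O[C@H]1CCC(C(C)(C)CC=C)=C(C)[C@H]1CCCl
F6 | step 5 | (1R,2S)-2-(2-chloroethyl)-3-methyl-4-(2-methylpent-4-en-2-yl)cyclohex-3-en-1-yl acetate | CC(=O)O[C@@H]1CCC(C(C)(C)CC=C)=C(C)[C@@H]1CCCl
F7 | step 7 | 4-[(3S,4R)-3-(2-chloroethyl)-4-hydroxy-2-methylcyclohex-1-en-1-yl]-4-methylpentan-2-one | O[C@@H]1CCC(C(C)(C)CC(C)=O)=C(C)[C@@H]1CCCl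
F8 | step 7 | 2-oxo analogue of 11 (C2 ketone in place of CH–OMe; all other centres as in 11) | O[C@@H]1CC[C@@H]2C(C)(C)CC(=O)C[C@@]2(C)[C@@H]1CCCl
F9 | step 7 | 2-hydroxy analogue of 11 (equatorial C2–OH in place of OMe; all other centres as in 11) | O[C@@H]1CC[C@@H]2C(C)(C)C[C@@H](O)C[C@@]2(C)[C@@H]1CCCl
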